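## Retrosynthetic overview

1. Target ⇐ fluoride desilylation ⇐ two Wittig couplings (C15 + C10 + C15) at C11=C12 and C11′=C12′: triol-half phosphonium salt, symmetrical C10 trienedial, furanoid-half phosphonium salt.
2. Furanoid half ⇐ gold-catalysed cycloisomerisation of an α-hydroxy vinylallene (axis-to-centre transfer sets C8′) ⇐ syn-SN2′ hydride opening of an alkynyl anti-epoxide.
3. Triol half ⇐ trans-hydroalumination of a propargylic trans-diol ⇐ invertive acid hydrolysis (at C5) of the alkynyl syn-epoxide.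
4. Both epoxides ⇐ one cyclohexenylmethanol by Sharpless epoxidation with either tartrate; C9–C11 (and C9′–C11′) come from the (E)-enol triflate of ethyl acetoacetate by Sonogashira coupling.
5. Cyclohexenylmethanol ⇐ ketoisophorone by ene-reductase and ketoreductase reductions, then enol triflate carbonylation. Ring order: carbocycle (bought) → oxiranes → dihydrofuran (closed at the C15 stage); no ring is formed after the polyene is built.

Assumption: 1, 9 and 28 are bought, the enzymes are commercial or recombinant preparations, TBDPS = tert-butyldiphenylsilyl, and carotenoid numbering (C1–C15, C1′–C15′) is used in the explanations.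

The stereochemical assignments (which tartrate gives which epoxide, the syn course of the hydride opening, allene axis → C8′) were derived by hand from CIP analysis and literature precedent; nothing was run or computed.

## Route

Step 1
Reactants: 1 ketoisophorone (2,6,6-trimethylcyclohex-2-ene-1,4-dione)
Product: 2 (6R)-2,2,6-trimethylcyclohexane-1,4-dione
Conditions: ene-reductase (flavin-dependent, Old Yellow Enzyme family), NAD+ (cat.), formate dehydrogenase, HCO2Na, KH2PO4/K2HPO4 buffer pH 6.8, 30 °C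
Reagents that add atoms: none
Why: Asymmetric biocatalytic conjugate reduction — the ene-reductase adds hydride from reduced flavin and a proton trans across the activated C=C, setting the first stereocentre (6R).

Step 2
Reactants: 2 (6R)-2,2,6-trimethylcyclohexane-1,4-dione
Product: 3 (4R,6R)-4-hydroxy-2,2,6-trimethylcyclohexan-1-one
Conditions: ketoreductase (NADH-dependent alcohol dehydrogenase of the levodione reductase type), NAD+ (cat.), formate dehydrogenase, HCO2Na, KH2PO4/K2HPO4 buffer pH 7.0, 30 °C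
Reagents that add atoms: none
Why: Enzymatic carbonyl reduction of the unhindered C4 ketone only, with hydride delivered to one face to give the (4R)-alcohol trans to the methyl group; this carbinol becomes C3 and C3′ of the target.

Step 3
Reactants: 3 (4R,6R)-4-hydroxy-2,2,6-trimethylcyclohexan-1-one
Product: 4 (4R,6R)-4-(TBDPSO)-2,2,6-trimethylcyclohexan-1-one
Conditions: TBDPSCl, imidazole, DMF, rt
Reagents that add atoms: tert-butyl(chloro)diphenylsilane, CC(C)(C)[Si](Cl)(c1ccccc1)c1ccccc1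
Why: Silyl ether formation; the TBDPS group survives the base, hydride, aqueous acid and organometallic steps ahead and is removed by fluoride at the end.

Step 4
Reactants: 4 (4R,6R)-4-(TBDPSO)-2,2,6-trimethylcyclohexan-1-one
Product: 6 (4R)-4-(TBDPSO)-2,6,6-trimethylcyclohex-1-en-1-yl trifluoromethanesulfonate, via potassium enolate 5 (not isolated)
Conditions: KN(SiMe3)2, THF, −78 °C; then PhNTf2, −78 → 0 °C
Reagents that add atoms: N-phenylbis(trifluoromethanesulfonimide), O=S(=O)(N(c1ccccc1)S(=O)(=O)C(F)(F)F)C(F)(F)F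
Why: Deprotonation at the only enolisable position and O-triflation of the enolate give the tetrasubstituted enol triflate; the methyl stereocentre, no longer needed, is erased.

Step 5
Reactants: 6 (4R)-4-(TBDPSO)-2,6,6-trimethylcyclohex-1-en-1-yl trifluoromethanesulfonate
Product: 7 methyl (4R)-4-(TBDPSO)-2,6,6-trimethylcyclohex-1-ene-1-carboxylate
Conditions: Pd(OAc)2 (5 mol %), PPh3, CO (1 atm), Et3N, MeOH–DMF, 60 °C
Reagents that add atoms: carbon monoxide, [C-]#[O+]; methanol, CO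
Why: Palladium-catalysed alkoxycarbonylation of the enol triflate (oxidative addition, CO insertion, methanolysis) installs C7.

Step 6
Reactants: 7 methyl (4R)-4-(TBDPSO)-2,6,6-trimethylcyclohex-1-ene-1-carboxylate
Product: 8 [(4R)-4-(TBDPSO)-2,6,6-trimethylcyclohex-1-en-1-yl]methanol
Conditions: i-Bu2AlH (DIBAL-H), CH2Cl2, −78 °C
Reagents that add atoms: none
Why: 1,2-Reduction of the enoate with DIBAL-H gives the allylic alcohol needed for directed epoxidation.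

Step 7
Reactants: 9 ethyl acetoacetate (ethyl 3-oxobutanoate)
Product: 10 ethyl (2E)-3-{[(trifluoromethyl)sulfonyl]oxy}but-2-enoate
Conditions: Tf2O, aq. Me4NOH, toluene, 0–5 °C
Reagents that add atoms: trifluoromethanesulfonic anhydride, O=S(=O)(OS(=O)(=O)C(F)(F)F)C(F)(F)F
Why: O-Triflation of the non-chelated tetramethylammonium enolate, which reacts in its E form; this geometry becomes the 9E and 9′E double bonds.

Step 8
Reactants: 8 [(4R)-4-(TBDPSO)-2,6,6-trimethylcyclohex-1-en-1-yl]methanol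
Product: 11 [(1R,4S,6R)-4-(TBDPSO)-2,2,6-trimethyl-7-oxabicyclo[4.1.0]heptan-1-yl]methanol (oxirane O anti to the silyloxy group)
Conditions: Ti(OiPr)4 (0.3 equiv), D-(−)-diethyl tartrate (0.36 equiv), t-BuOOH, 4 Å MS, CH2Cl2, −20 °C
Reagents that add atoms: tert-butyl hydroperoxide, CC(C)(C)OO
Why: Katsuki–Sharpless asymmetric epoxidation under reagent control — the D-(−)-tartrate complex delivers oxygen to the face anti to the silyloxy group (matched with the substrate bias), setting the future C5′ configuration.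

Step 9
Reactants: 11 [(1R,4S,6R)-4-(TBDPSO)-2,2,6-trimethyl-7-oxabicyclo[4.1.0]heptan-1-yl]methanol
Product: 12 (1S,4S,6R)-4-(TBDPSO)-2,2,6-trimethyl-7-oxabicyclo[4.1.0]heptane-1-carbaldehyde
Conditions: Dess–Martin periodinane, pyridine, CH2Cl2, 0 °C → rt
Reagents that add atoms: none
Why: Dess–Martin oxidation of the neopentyl primary alcohol under buffered conditions; the aldehyde has no α-hydrogen and cannot epimerise.

Step 10
Reactants: 12 (1S,4S,6R)-4-(TBDPSO)-2,2,6-trimethyl-7-oxabicyclo[4.1.0]heptane-1-carbaldehyde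
Product: 13 (1R,4S,6R)-4-(TBDPSO)-1-ethynyl-2,2,6-trimethyl-7-oxabicyclo[4.1.0]heptane
Conditions: dimethyl (1-diazo-2-oxopropyl)phosphonate, K2CO3, MeOH, 0 °C → rt
Reagents that add atoms: dimethyl (1-diazo-2-oxopropyl)phosphonate (Ohira–Bestmann reagent), COP(=O)(OC)C(=[N+]=[N-])C(C)=O
Why: Seyferth–Gilbert homologation in the Ohira–Bestmann variant (olefination, loss of N2, 1,2-shift of the alkylidene carbene) turns the aldehyde into the terminal alkyne without touching the oxirane.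

Step 11
Reactants: 13 (1R,4S,6R)-4-(TBDPSO)-1-ethynyl-2,2,6-trimethyl-7-oxabicyclo[4.1.0]heptane, 10 ethyl (2E)-3-{[(trifluoromethyl)sulfonyl]oxy}but-2-enoate
Product: 14 ethyl (2E)-5-[(1R,4S,6R)-4-(TBDPSO)-2,2,6-trimethyl-7-oxabicyclo[4.1.0]heptan-1-yl]-3-methylpent-2-en-4-ynoate
Conditions: PdCl2(PPh3)2 (3 mol %), CuI (5 mol %), Et3N, THF, rt
Reagents that add atoms: none
Why: Sonogashira coupling of the terminal alkyne with the enol triflate proceeds with retention of the E geometry and leaves the oxirane intact.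

Step 12
Reactants: 14 ethyl (2E)-5-[(1R,4S,6R)-4-(TBDPSO)-2,2,6-trimethyl-7-oxabicyclo[4.1.0]heptan-1-yl]-3-methylpent-2-en-4-ynoate
Product: 15 (2E)-5-[(2R,4S)-4-(TBDPSO)-2-hydroxy-2,6,6-trimethylcyclohexylidene]-3-methylpenta-2,4-dien-1-ol with aR allene axis (6R in carotenoid numbering; the allenic C–H lies on the face of the tertiary OH)
Conditions: i-Bu2AlH (5 equiv), CH2Cl2, −78 → 0 °C
Reagents that add atoms: none
Why: DIBAL-H reduces the ester and, bound to the oxirane oxygen, delivers hydride to the distal alkyne carbon on the same face (syn-SN2′ reduction of a propargylic epoxide), so the C–O bond at the methyl-bearing carbon is retained and the allene axis is fixed.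

Step 13
Reactants: 15 (2E)-5-[(2R,4S)-4-(TBDPSO)-2-hydroxy-2,6,6-trimethylcyclohexylidene]-3-methylpenta-2,4-dien-1-ol (aR)
Product: 16 (2E)-3-[(2S,6S,7aR)-6-(TBDPSO)-4,4,7a-trimethyl-2,4,5,6,7,7a-hexahydro-1-benzofuran-2-yl]but-2-en-1-ol
Conditions: AuCl3 (5 mol %), THF, 0 °C → rt, dark
Reagents that add atoms: none
Why: Gold-catalysed 5-endo cycloisomerisation of the α-hydroxyallene — the tertiary OH adds to the gold-activated distal C=C anti to the metal and protodeauration follows, so the allene axis is transferred completely to the new C2 centre (S, C8′ of the target).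

Step 14
Reactants: 16 (2E)-3-[(2S,6S,7aR)-6-(TBDPSO)-4,4,7a-trimethyl-2,4,5,6,7,7a-hexahydro-1-benzofuran-2-yl]but-2-en-1-ol
Product: 18 triphenyl{(2E)-3-[(2S,6S,7aR)-6-(TBDPSO)-4,4,7a-trimethyl-2,4,5,6,7,7a-hexahydro-1-benzofuran-2-yl]but-2-en-1-yl}phosphonium bromide, via allylic bromide 17 (not isolated)
Conditions: CBr4, PPh3, 2,6-lutidine, CH2Cl2, −20 → 0 °C; then PPh3, EtOAc, rt
Reagents that add atoms: tetrabromomethane, BrC(Br)(Br)Br; triphenylphosphine, c1ccc(cc1)P(c1ccccc1)c1ccccc1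
Why: Appel bromination of the primary allylic alcohol under neutral conditions followed by SN2 quaternisation of PPh3, so no acid reaches the bis-allylic ether centre.

Step 15
Reactants: 8 [(4R)-4-(TBDPSO)-2,6,6-trimethylcyclohex-1-en-1-yl]methanol
Product: 19 [(1S,4S,6S)-4-(TBDPSO)-2,2,6-trimethyl-7-oxabicyclo[4.1.0]heptan-1-yl]methanol (oxirane O syn to the silyloxy group)
Conditions: Ti(OiPr)4 (0.3 equiv), L-(+)-diethyl tartrate (0.36 equiv), t-BuOOH, 4 Å MS, CH2Cl2, −20 °C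
Reagents that add atoms: tert-butyl hydroperoxide, CC(C)(C)OO
Why: Katsuki–Sharpless epoxidation with the enantiomeric tartrate — reagent control overrides the modest substrate bias and places the oxygen syn to the silyloxy group.

Step 16
Reactants: 19 [(1S,4S,6S)-4-(TBDPSO)-2,2,6-trimethyl-7-oxabicyclo[4.1.0]heptan-1-yl]methanol
Product: 20 (1R,4S,6S)-4-(TBDPSO)-2,2,6-trimethyl-7-oxabicyclo[4.1.0]heptane-1-carbaldehyde
Conditions: Dess–Martin periodinane, pyridine, CH2Cl2, 0 °C → rt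
Reagents that add atoms: none
Why: Dess–Martin oxidation of the primary alcohol to a non-enolisable aldehyde.

Step 17
Reactants: 20 (1R,4S,6S)-4-(TBDPSO)-2,2,6-trimethyl-7-oxabicyclo[4.1.0]heptane-1-carbaldehyde
Product: 21 (1S,4S,6S)-4-(TBDPSO)-1-ethynyl-2,2,6-trimethyl-7-oxabicyclo[4.1.0]heptane
Conditions: dimethyl (1-diazo-2-oxopropyl)phosphonate, K2CO3, MeOH, 0 °C → rt
Reagents that add atoms: dimethyl (1-diazo-2-oxopropyl)phosphonate (Ohira–Bestmann reagent), COP(=O)(OC)C(=[N+]=[N-])C(C)=O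
Why: Seyferth–Gilbert (Ohira–Bestmann) homologation of the aldehyde to the terminal alkyne.

Step 18
Reactants: 21 (1S,4S,6S)-4-(TBDPSO)-1-ethynyl-2,2,6-trimethyl-7-oxabicyclo[4.1.0]heptane
Product: 22 (1R,2S,5S)-5-(TBDPSO)-2-ethynyl-1,3,3-trimethylcyclohexane-1,2-diol
Conditions: HClO4 (0.2 M), THF–H2O 3:1, 0 °C → rt
Reagents that add atoms: water, O
Why: Acid-catalysed, SN2-like trans-diaxial hydrolysis of the epoxide — water attacks the methyl-bearing carbon with inversion because the other carbon is neopentyl and its cation is destabilised by the ethynyl group, giving the trans-diol with the C5 (R) and C6 configurations of the target.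

Step 19
Reactants: 22 (1R,2S,5S)-5-(TBDPSO)-2-ethynyl-1,3,3-trimethylcyclohexane-1,2-diol, 10 ethyl (2E)-3-{[(trifluoromethyl)sulfonyl]oxy}but-2-enoate
Product: 23 ethyl (2E)-5-[(1S,2R,4S)-4-(TBDPSO)-1,2-dihydroxy-2,6,6-trimethylcyclohexyl]-3-methylpent-2-en-4-ynoate
Conditions: PdCl2(PPh3)2 (3 mol %), CuI (5 mol %), Et3N, THF, rt
Reagents that add atoms: none
Why: Sonogashira coupling of the tertiary propargylic alcohol with the E enol triflate, with retention of geometry.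

Step 20
Reactants: 23 ethyl (2E)-5-[(1S,2R,4S)-4-(TBDPSO)-1,2-dihydroxy-2,6,6-trimethylcyclohexyl]-3-methylpent-2-en-4-ynoate
Product: 24 (2E)-5-[(1S,2R,4S)-4-(TBDPSO)-1,2-dihydroxy-2,6,6-trimethylcyclohexyl]-3-methylpent-2-en-4-yn-1-ol
Conditions: i-Bu2AlH (5 equiv), CH2Cl2, −78 °C
Reagents that add atoms: none
Why: Clean 1,2-reduction of the conjugated ester with DIBAL-H at low temperature, leaving the alkyne for the directed reduction.

Step 21
Reactants: 24 (2E)-5-[(1S,2R,4S)-4-(TBDPSO)-1,2-dihydroxy-2,6,6-trimethylcyclohexyl]-3-methylpent-2-en-4-yn-1-ol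
Product: 25 (2E,4E)-5-[(1R,2R,4S)-4-(TBDPSO)-1,2-dihydroxy-2,6,6-trimethylcyclohexyl]-3-methylpenta-2,4-dien-1-ol
Conditions: NaAlH2(OCH2CH2OMe)2 (Red-Al, 5 equiv), THF, 0 °C → rt
Reagents that add atoms: none
Why: Propargylic-alkoxide-directed trans-hydroalumination followed by protonolysis gives only the E alkene (7E) and does not touch the other double bond.

Step 22
Reactants: 25 (2E,4E)-5-[(1R,2R,4S)-4-(TBDPSO)-1,2-dihydroxy-2,6,6-trimethylcyclohexyl]-3-methylpenta-2,4-dien-1-ol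
Product: 27 {(2E,4E)-5-[(1R,2R,4S)-4-(TBDPSO)-1,2-dihydroxy-2,6,6-trimethylcyclohexyl]-3-methylpenta-2,4-dien-1-yl}triphenylphosphonium bromide, via allylic bromide 26 (not isolated)
Conditions: CBr4, PPh3, 2,6-lutidine, CH2Cl2, −20 → 0 °C; then PPh3, EtOAc, rt
Reagents that add atoms: tetrabromomethane, BrC(Br)(Br)Br; triphenylphosphine, c1ccc(cc1)P(c1ccccc1)c1ccccc1
Why: Appel bromination is selective for the primary allylic alcohol over the two tertiary ones, and SN2 quaternisation of PPh3 at the unhindered terminus gives the Wittig salt without acid.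

Step 23
Reactants: 27 {(2E,4E)-5-[(1R,2R,4S)-4-(TBDPSO)-1,2-dihydroxy-2,6,6-trimethylcyclohexyl]-3-methylpenta-2,4-dien-1-yl}triphenylphosphonium bromide, 28 (2E,4E,6E)-2,7-dimethylocta-2,4,6-trienedial
Product: 30 (2E,4E,6E,8E,10E,12E)-13-[(1R,2R,4S)-4-(TBDPSO)-1,2-dihydroxy-2,6,6-trimethylcyclohexyl]-2,7,11-trimethyltrideca-2,4,6,8,10,12-hexaenal, via phosphonium ylide 29 (not isolated)
Conditions: 28 (3 equiv), NaOMe, MeOH–CH2Cl2, 0 °C → rt; then EtOAc, 70 °C, dark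
Reagents that add atoms: none
Why: Wittig olefination of the semi-stabilised allylic ylide with an excess of the symmetrical dialdehyde gives the mono-adduct, and the hindered Z isomer at the new 11,12 bond isomerises to E on warming.

Step 24
Reactants: 18 triphenyl{(2E)-3-[(2S,6S,7aR)-6-(TBDPSO)-4,4,7a-trimethyl-2,4,5,6,7,7a-hexahydro-1-benzofuran-2-yl]but-2-en-1-yl}phosphonium bromide, 30 (2E,4E,6E,8E,10E,12E)-13-[(1R,2R,4S)-4-(TBDPSO)-1,2-dihydroxy-2,6,6-trimethylcyclohexyl]-2,7,11-trimethyltrideca-2,4,6,8,10,12-hexaenal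
Product: 32 (3S,5R,6R,3′S,5′R,8′S)-3,3′-bis-O-TBDPS-5′,8′-epoxy-5,6,5′,8′-tetrahydro-β,β-carotene-3,5,6,3′-tetrol (all-E), via phosphonium ylide 31 (not isolated)
Conditions: NaOMe, MeOH–CH2Cl2, 0 °C → rt, Ar, dark; then EtOAc, 70 °C
Reagents that add atoms: none
Why: The second Wittig olefination joins the halves under base-only conditions that leave the acid-labile dihydrofuran centre untouched, and the hindered 11′Z isomer is isomerised thermally to all-E.

Step 25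
Reactants: 32 (3S,5R,6R,3′S,5′R,8′S)-3,3′-bis-O-TBDPS-5′,8′-epoxy-5,6,5′,8′-tetrahydro-β,β-carotene-3,5,6,3′-tetrol
Product: 33 (3S,5R,6R,3′S,5′R,8′S)-5′,8′-epoxy-5,6,5′,8′-tetrahydro-β,β-carotene-3,5,6,3′-tetrol (target, CNP0210286.3)
Conditions: Bu4NF, THF, rt, Ar, dark
Reagents that add atoms: none
Why: Fluoride-induced cleavage of both silyl ethers under non-acidic conditions preserves the furanoid C8′ centre and the tertiary allylic alcohol.

## Compound list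

1 | ketoisophorone (2,6,6-trimethylcyclohex-2-ene-1,4-dione) | CC1=CC(=O)CC(C)(C)C1=O | starting material
2 | (6R)-2,2,6-trimethylcyclohexane-1,4-dione | C[C@@H]1CC(=O)CC(C)(C)C1=O | intermediate
3 | (4R,6R)-4-hydroxy-2,2,6-trimethylcyclohexan-1-one | C[C@@H]1C[C@@H](O)CC(C)(C)C1=O | intermediate
4 | (4R,6R)-4-(TBDPSO)-2,2,6-trimethylcyclohexan-1-one | C[C@@H]1C[C@@H](O[Si](c2ccccc2)(c2ccccc2)C(C)(C)C)CC(C)(C)C1=O | intermediate
5 | potassium (4R)-4-(TBDPSO)-2,6,6-trimethylcyclohex-1-en-1-olate | [K+].CC1=C([O-])C(C)(C)C[C@H](O[Si](c2ccccc2)(c2ccccc2)C(C)(C)C)C1 | intermediate (not isolated)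
6 | (4R)-4-(TBDPSO)-2,6,6-trimethylcyclohex-1-en-1-yl trifluoromethanesulfonate | CC1=C(OS(=O)(=O)C(F)(F)F)C(C)(C)C[C@H](O[Si](c2ccccc2)(c2ccccc2)C(C)(C)C)C1 | intermediate
7 | methyl (4R)-4-(TBDPSO)-2,6,6-trimethylcyclohex-1-ene-1-carboxylate | CC1=C(C(=O)OC)C(C)(C)C[C@H](O[Si](c2ccccc2)(c2ccccc2)C(C)(C)C)C1 | intermediate
8 | [(4R)-4-(TBDPSO)-2,6,6-trimethylcyclohex-1-en-1-yl]methanol | CC1=C(CO)C(C)(C)C[C@H](O[Si](c2ccccc2)(c2ccccc2)C(C)(C)C)C1 | intermediate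
9 | ethyl acetoacetate | CCOC(=O)CC(C)=O | starting material
10 | ethyl (2E)-3-{[(trifluoromethyl)sulfonyl]oxy}but-2-enoate | CCOC(=O)/C=C(\C)OS(=O)(=O)C(F)(F)F | intermediate
11 | [(1R,4S,6R)-4-(TBDPSO)-2,2,6-trimethyl-7-oxabicyclo[4.1.0]heptan-1-yl]methanol | OC[C@@]12O[C@]1(C)C[C@@H](O[Si](c3ccccc3)(c3ccccc3)C(C)(C)C)CC2(C)C | intermediate
12 | (1S,4S,6R)-4-(TBDPSO)-2,2,6-trimethyl-7-oxabicyclo[4.1.0]heptane-1-carbaldehyde | O=C[C@@]12O[C@]1(C)C[C@@H](O[Si](c3ccccc3)(c3ccccc3)C(C)(C)C)CC2(C)C | intermediate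
13 | (1R,4S,6R)-4-(TBDPSO)-1-ethynyl-2,2,6-trimethyl-7-oxabicyclo[4.1.0]heptane | C#C[C@@]12O[C@]1(C)C[C@@H](O[Si](c3ccccc3)(c3ccccc3)C(C)(C)C)CC2(C)C | intermediate
14 | ethyl (2E)-5-[(1R,4S,6R)-4-(TBDPSO)-2,2,6-trimethyl-7-oxabicyclo[4.1.0]heptan-1-yl]-3-methylpent-2-en-4-ynoate | CCOC(=O)/C=C(\C)C#C[C@@]12O[C@]1(C)C[C@@H](O[Si](c3ccccc3)(c3ccccc3)C(C)(C)C)CC2(C)C | intermediate
15 | (2E)-5-[(2R,4S)-4-(TBDPSO)-2-hydroxy-2,6,6-trimethylcyclohexylidene]-3-methylpenta-2,4-dien-1-ol, aR allene axis | [H]C(/C(C)=C/CO)=[C@]=C1C(C)(C)C[C@H](O[Si](c2ccccc2)(c2ccccc2)C(C)(C)C)C[C@@]1(C)O | intermediate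
16 | (2E)-3-[(2S,6S,7aR)-6-(TBDPSO)-4,4,7a-trimethyl-2,4,5,6,7,7a-hexahydro-1-benzofuran-2-yl]but-2-en-1-ol | OC/C=C(\C)[C@@H]1C=C2C(C)(C)C[C@H](O[Si](c3ccccc3)(c3ccccc3)C(C)(C)C)C[C@@]2(C)O1 | intermediate
17 | (2S,6S,7aR)-2-[(2E)-4-bromobut-2-en-2-yl]-6-(TBDPSO)-4,4,7a-trimethyl-2,4,5,6,7,7a-hexahydro-1-benzofuran | BrC/C=C(\C)[C@@H]1C=C2C(C)(C)C[C@H](O[Si](c3ccccc3)(c3ccccc3)C(C)(C)C)C[C@@]2(C)O1 | intermediate (not isolated)
18 | triphenyl{(2E)-3-[(2S,6S,7aR)-6-(TBDPSO)-4,4,7a-trimethyl-2,4,5,6,7,7a-hexahydro-1-benzofuran-2-yl]but-2-en-1-yl}phosphonium bromide | [Br-].C(/C=C(\C)[C@@H]1C=C2C(C)(C)C[C@H](O[Si](c3ccccc3)(c3ccccc3)C(C)(C)C)C[C@@]2(C)O1)[P+](c1ccccc1)(c1ccccc1)c1ccccc1 | intermediate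
19 | [(1S,4S,6S)-4-(TBDPSO)-2,2,6-trimethyl-7-oxabicyclo[4.1.0]heptan-1-yl]methanol | OC[C@]12O[C@@]1(C)C[C@@H](O[Si](c3ccccc3)(c3ccccc3)C(C)(C)C)CC2(C)C | intermediate
20 | (1R,4S,6S)-4-(TBDPSO)-2,2,6-trimethyl-7-oxabicyclo[4.1.0]heptane-1-carbaldehyde | O=C[C@]12O[C@@]1(C)C[C@@H](O[Si](c3ccccc3)(c3ccccc3)C(C)(C)C)CC2(C)C | intermediate
21 | (1S,4S,6S)-4-(TBDPSO)-1-ethynyl-2,2,6-trimethyl-7-oxabicyclo[4.1.0]heptane | C#C[C@]12O[C@@]1(C)C[C@@H](O[Si](c3ccccc3)(c3ccccc3)C(C)(C)C)CC2(C)C | intermediate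
22 | (1R,2S,5S)-5-(TBDPSO)-2-ethynyl-1,3,3-trimethylcyclohexane-1,2-diol | C#C[C@@]1(O)C(C)(C)C[C@H](O[Si](c2ccccc2)(c2ccccc2)C(C)(C)C)C[C@@]1(C)O | intermediate
23 | ethyl (2E)-5-[(1S,2R,4S)-4-(TBDPSO)-1,2-dihydroxy-2,6,6-trimethylcyclohexyl]-3-methylpent-2-en-4-ynoate | CCOC(=O)/C=C(\C)C#C[C@@]1(O)C(C)(C)C[C@H](O[Si](c2ccccc2)(c2ccccc2)C(C)(C)C)C[C@@]1(C)O | intermediate
24 | (2E)-5-[(1S,2R,4S)-4-(TBDPSO)-1,2-dihydroxy-2,6,6-trimethylcyclohexyl]-3-methylpent-2-en-4-yn-1-ol | OC/C=C(\C)C#C[C@@]1(O)C(C)(C)C[C@H](O[Si](c2ccccc2)(c2ccccc2)C(C)(C)C)C[C@@]1(C)O | intermediate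
25 | (2E,4E)-5-[(1R,2R,4S)-4-(TBDPSO)-1,2-dihydroxy-2,6,6-trimethylcyclohexyl]-3-methylpenta-2,4-dien-1-ol | OC/C=C(C)/C=C/[C@@]1(O)C(C)(C)C[C@H](O[Si](c2ccccc2)(c2ccccc2)C(C)(C)C)C[C@@]1(C)O | intermediate
26 | (1R,2R,5S)-2-[(1E,3E)-5-bromo-3-methylpenta-1,3-dien-1-yl]-5-(TBDPSO)-1,3,3-trimethylcyclohexane-1,2-diol | BrC/C=C(C)/C=C/[C@@]1(O)C(C)(C)C[C@H](O[Si](c2ccccc2)(c2ccccc2)C(C)(C)C)C[C@@]1(C)O | intermediate (not isolated)
27 | {(2E,4E)-5-[(1R,2R,4S)-4-(TBDPSO)-1,2-dihydroxy-2,6,6-trimethylcyclohexyl]-3-methylpenta-2,4-dien-1-yl}triphenylphosphonium bromide | [Br-].C(/C=C(C)/C=C/[C@@]1(O)C(C)(C)C[C@H](O[Si](c2ccccc2)(c2ccccc2)C(C)(C)C)C[C@@]1(C)O)[P+](c1ccccc1)(c1ccccc1)c1ccccc1 | intermediate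
28 | (2E,4E,6E)-2,7-dimethylocta-2,4,6-trienedial | O=C/C(C)=C/C=C/C=C(\C)C=O | starting material
29 | triphenylphosphonium ylide of 27 | [CH-](/C=C(C)/C=C/[C@@]1(O)C(C)(C)C[C@H](O[Si](c2ccccc2)(c2ccccc2)C(C)(C)C)C[C@@]1(C)O)[P+](c1ccccc1)(c1ccccc1)c1ccccc1 | intermediate (not isolated)
30 | (2E,4E,6E,8E,10E,12E)-13-[(1R,2R,4S)-4-(TBDPSO)-1,2-dihydroxy-2,6,6-trimethylcyclohexyl]-2,7,11-trimethyltrideca-2,4,6,8,10,12-hexaenal | CC(/C=C/C=C(C)/C=C/[C@@]1(O)C(C)(C)C[C@H](O[Si](c2ccccc2)(c2ccccc2)C(C)(C)C)C[C@@]1(C)O)=C\C=C\C=C(C)\C=O | intermediate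
31 | triphenylphosphonium ylide of 18 | [CH-](/C=C(\C)[C@@H]1C=C2C(C)(C)C[C@H](O[Si](c3ccccc3)(c3ccccc3)C(C)(C)C)C[C@@]2(C)O1)[P+](c1ccccc1)(c1ccccc1)c1ccccc1 | intermediate (not isolated)
32 | (3S,5R,6R,3′S,5′R,8′S)-3,3′-bis-O-TBDPS-5′,8′-epoxy-5,6,5′,8′-tetrahydro-β,β-carotene-3,5,6,3′-tetrol | CC(/C=C/C=C(C)/C=C/[C@@]1(O)C(C)(C)C[C@H](O[Si](c2ccccc2)(c2ccccc2)C(C)(C)C)C[C@@]1(C)O)=C\C=C\C=C(C)\C=C\C=C(/C)[C@@H]1C=C2C(C)(C)C[C@H](O[Si](c3ccccc3)(c3ccccc3)C(C)(C)C)C[C@@]2(C)O1 | intermediate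
33 | (3S,5R,6R,3′S,5′R,8′S)-5′,8′-epoxy-5,6,5′,8′-tetrahydro-β,β-carotene-3,5,6,3′-tetrol | CC(/C=C/C=C(C)/C=C/[C@@]1(O)C(C)(C)C[C@H](O)C[C@@]1(C)O)=C\C=C\C=C(C)\C=C\C=C(/C)[C@@H]1C=C2C(C)(C)C[C@H](O)C[C@@]2(C)O1 | target

## Step count and risks

Total step count: 25. Longest linear sequence: 17 steps (steps 1–6, then 15–25).

Most likely to fail, step 13 (gold cycloisomerisation). The vinylallene may react through other gold pathways, or the Lewis-acidic gold may ionise the new bis-allylic ether and erode the C2 configuration. Fallback: set out from 15 and close the ring by electrophile-induced 5-endo iodoetherification (N-iodosuccinimide, NaHCO3, CH2Cl2, 0 °C). The oxygen can still only attack the allene terminus from the ring side, so the same axis-to-centre transfer operates and gives the vinyl iodide (2E)-3-[(2R,6S,7aR)-6-(TBDPSO)-3-iodo-4,4,7a-trimethyl-2,4,5,6,7,7a-hexahydro-1-benzofuran-2-yl]but-2-en-1-ol F1. Palladium-catalysed hydrodeiodination (Pd(PPh3)4, Bu3SnH, THF, rt) then returns to the route at 16.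

Second, step 18 (epoxide hydrolysis). Ionisation could occur at the wrong carbon, or the tertiary cation could undergo semipinacol ring contraction or elimination. Fallback: set out from 19 and use chelation-controlled opening of the 2,3-epoxy alcohol at its distal carbon (Ti(OiPr)4, PhCO2H, CH2Cl2, rt) to give (1R,2S,5S)-5-(TBDPSO)-2-hydroxy-2-(hydroxymethyl)-1,3,3-trimethylcyclohexyl benzoate F2. Parikh–Doering oxidation (SO3·pyridine, DMSO, Et3N) gives (1R,2R,5S)-5-(TBDPSO)-2-formyl-2-hydroxy-1,3,3-trimethylcyclohexyl benzoate F3. Ohira–Bestmann homologation (K2CO3, MeOH, 0 °C) gives (1R,2S,5S)-5-(TBDPSO)-2-ethynyl-2-hydroxy-1,3,3-trimethylcyclohexyl benzoate F4, and benzoate methanolysis (K2CO3, MeOH, 40 °C) comes back to the route at 22.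

Third, step 24 (final Wittig coupling). Ylide 31 carries a ring oxygen that could be expelled (vinylogous β-elimination), and the semi-stabilised ylide may react sluggishly with the hexaenal. Fallback: set out from 16 and switch to a Julia–Kocienski olefination. Mitsunobu thioetherification (1-phenyl-1H-tetrazole-5-thiol, PPh3, diisopropyl azodicarboxylate, THF, 0 °C) gives 5-({(2E)-3-[(2S,6S,7aR)-6-(TBDPSO)-4,4,7a-trimethyl-2,4,5,6,7,7a-hexahydro-1-benzofuran-2-yl]but-2-en-1-yl}sulfanyl)-1-phenyl-1H-tetrazole F5. Oxidation ((NH4)6Mo7O24·4H2O cat., 30% H2O2, EtOH, 0 °C → rt) gives the sulfone 5-({(2E)-3-[(2S,6S,7aR)-6-(TBDPSO)-4,4,7a-trimethyl-2,4,5,6,7,7a-hexahydro-1-benzofuran-2-yl]but-2-en-1-yl}sulfonyl)-1-phenyl-1H-tetrazole F6. Adding NaN(SiMe3)2 to a mixture of this sulfone and 30 (THF, −78 °C → rt, Barbier mode so the carbanion is trapped at once), then thermal Z → E isomerisation, comes back to the route at 32.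

## Further compounds

F1 | step 13 | (2E)-3-[(2R,6S,7aR)-6-(TBDPSO)-3-iodo-4,4,7a-trimethyl-2,4,5,6,7,7a-hexahydro-1-benzofuran-2-yl]but-2-en-1-ol | OC/C=C(\C)[C@@H]1C(I)=C2C(C)(C)C[C@H](O[Si](c3ccccc3)(c3ccccc3)C(C)(C)C)C[C@@]2(C)O1
F2 | step 18 | (1R,2S,5S)-5-(TBDPSO)-2-hydroxy-2-(hydroxymethyl)-1,3,3-trimethylcyclohexyl benzoate | OC[C@@]1(O)C(C)(C)C[C@H](O[Si](c2ccccc2)(c2ccccc2)C(C)(C)C)C[C@@]1(C)OC(=O)c1ccccc1
F3 | step 18 | (1R,2R,5S)-5-(TBDPSO)-2-formyl-2-hydroxy-1,3,3-trimethylcyclohexyl benzoate | O=C[C@@]1(O)C(C)(C)C[C@H](O[Si](c2ccccc2)(c2ccccc2)C(C)(C)C)C[C@@]1(C)OC(=O)c1ccccc1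
F4 | step 18 | (1R,2S,5S)-5-(TBDPSO)-2-ethynyl-2-hydroxy-1,3,3-trimethylcyclohexyl benzoate | C#C[C@@]1(O)C(C)(C)C[C@H](O[Si](c2ccccc2)(c2ccccc2)C(C)(C)C)C[C@@]1(C)OC(=O)c1ccccc1
F5 | step 24 | 5-({(2E)-3-[(2S,6S,7aR)-6-(TBDPSO)-4,4,7a-trimethyl-2,4,5,6,7,7a-hexahydro-1-benzofuran-2-yl]but-2-en-1-yl}sulfanyl)-1-phenyl-1H-tetrazole | c1ccccc1-n1nnnc1SC/C=C(\C)[C@@H]1C=C2C(C)(C)C[C@H](O[Si](c3ccccc3)(c3ccccc3)C(C)(C)C)C[C@@]2(C)O1
F6 | step 24 | 5-({(2E)-3-[(2S,6S,7aR)-6-(TBDPSO)-4,4,7a-trimethyl-2,4,5,6,7,7a-hexahydro-1-benzofuran-2-yl]but-2-en-1-yl}sulfonyl)-1-phenyl-1H-tetrazole | c1ccccc1-n1nnnc1S(=O)(=O)C/C=C(\C)[C@@H]1C=C2C(C)(C)C[C@H](O[Si](c3ccccc3)(c3ccccc3)C(C)(C)C)C[C@@]2(C)O1
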